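**Retrosynthetic overview**

1. Feature: ring B is a benzene ring with oxygen on three alternating carbons (one OMe, two OH). The CH2 bridge to pyranone ring A sits on the carbon between the OMe carbon and one OH carbon, and the acyl group on the carbon between the two OH carbons.
2. Endgame disconnections: two O–CH3 bonds (BCl3) and the aryl–acyl C–C bond (Fries shift from the single free phenol); (R)-2-methylbutanoic acid brings the only stereocentre.
3. Key disconnection: ring B is built around the bridge from 3-methoxycyclobutenone 15 and methoxyacetylene by a vinylketene/ynol ether benzannulation. The three oxygens arrive differentiated: OH from the ketene carbonyl, one OMe from 15, one OMe from the alkyne.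
4. 15 comes from a ketene/ynol ether [2+2] of the acid chloride of pyranonylpropanoic acid 9; the three-carbon arm is put on C3 of ring A by bromination, Heck coupling and hydrogenation.
5. Ring order: ring A (step 2, from pentan-3-one enol silane and malonyl dichloride), then the four-membered ring (step 8), then ring B (step 9).

Key step: step 9

Assumption: (R)-2-methylbutanoic acid of high enantiomeric purity is taken as purchasable. Methoxyacetylene is used in both cycloadditions because it has no β-hydrogen and so cannot fragment thermally to ketene and an alkene, as ethyl ynol ethers do near 100–120 °C.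

**Route**

Step 1
Reactants: 1 pentan-3-one
Product: 2 (Z)-3-(trimethylsilyloxy)pent-2-ene
Conditions: TMSOTf, Et3N, CH2Cl2, 0 °C → rt; distil
Reagents that add atoms: trimethylsilyl trifluoromethanesulfonate, C[Si](C)(C)OS(=O)(=O)C(F)(F)F
Why: Soft enolisation and O-silylation (silyl enol ether formation) of a symmetrical ketone can give only one constitutional isomer, and the alkene geometry is lost in step 2.

Step 2
Reactants: 2 (Z)-3-(trimethylsilyloxy)pent-2-ene; 3 malonyl dichloride
Product: 4 6-ethyl-4-hydroxy-5-methylpyran-2-one
Conditions: Et2O, −78 °C → rt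
Reagents that add atoms: none
Why: Acylative pyranone annulation: one acid chloride group C-acylates the enol silane, the other O-acylates the resulting diketone enol, and the product rests as the 4-hydroxy-2-pyranone with the ketone carbons as C5 (methyl) and C6 (ethyl) of ring A.

Step 3
Reactants: 4 6-ethyl-4-hydroxy-5-methylpyran-2-one
Product: 5 6-ethyl-4-methoxy-5-methylpyran-2-one
Conditions: Me2SO4, K2CO3, acetone, reflux
Reagents that add atoms: dimethyl sulfate, COS(=O)(=O)OC
Why: O-Alkylation of the acidic 4-hydroxyl (a vinylogous carboxylic acid) under carbonate/dimethyl sulfate conditions should favour the 4-methoxy-2-pyranone, which masks the enol for the acid chloride and ketene chemistry to come.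

Step 4
Reactants: 5 6-ethyl-4-methoxy-5-methylpyran-2-one
Product: 6 3-bromo-6-ethyl-4-methoxy-5-methylpyran-2-one
Conditions: NBS, MeCN, rt, dark
Reagents that add atoms: N-bromosuccinimide, O=C1CCC(=O)N1Br
Why: Electrophilic bromination should occur at C3, the only ring CH and the nucleophilic β-carbon of the enol ether, while ionic conditions in the dark spare the allylic methyl and ethyl groups.

Step 5
Reactants: 6 3-bromo-6-ethyl-4-methoxy-5-methylpyran-2-one; 7 benzyl acrylate
Product: 8 benzyl (E)-3-(6-ethyl-4-methoxy-5-methyl-2-oxopyran-3-yl)prop-2-enoate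
Conditions: Pd(OAc)2 (5 mol %), P(o-tol)3, Et3N, DMF, 100 °C
Reagents that add atoms: none
Why: Mizoroki–Heck reaction: zerovalent palladium inserts into the C3–Br bond, the acrylate inserts syn and β-hydride elimination gives the (E)-alkene, which brings all three carbons of the future ketene arm.

Step 6
Reactants: 8 benzyl (E)-3-(6-ethyl-4-methoxy-5-methyl-2-oxopyran-3-yl)prop-2-enoate
Product: 9 3-(6-ethyl-4-methoxy-5-methyl-2-oxopyran-3-yl)propanoic acid
Conditions: H2 (1 atm), 10% Pd/C, EtOAc, rt
Reagents that add atoms: none
Why: Heterogeneous hydrogenation saturates the disubstituted acrylate double bond and hydrogenolyses the benzyl ester in one operation, while the tetrasubstituted double bonds of the pyranone should be too hindered to be reduced at one atmosphere.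

Step 7
Reactants: 10 chloroacetaldehyde dimethyl acetal
Product: 12 methoxyacetylene, via sodium methoxyacetylide 11 (not isolated)
Conditions: NaNH2 (3 equiv), liquid NH3, −33 °C; then cold saturated aqueous NaCl; distil into a −78 °C trap
Reagents that add atoms: none
Why: Double β-elimination with sodium amide (loss of methanol, then of hydrogen chloride) gives the acetylide, and protonation releases the low-boiling ynol ether, which is kept as a cold stock solution.

Step 8
Reactants: 9 3-(6-ethyl-4-methoxy-5-methyl-2-oxopyran-3-yl)propanoic acid; 12 methoxyacetylene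
Product: 15 (±)-3-[(2-methoxy-4-oxocyclobut-2-en-1-yl)methyl]-6-ethyl-4-methoxy-5-methylpyran-2-one, via acid chloride 13 (not isolated), via ketene 14 (not isolated)
Conditions: (COCl)2, DMF (cat.), CH2Cl2, 0 °C → rt, evaporate; then slow addition to 12 (5 equiv), Et3N, CH2Cl2, 0 °C → rt, closed vessel
Reagents that add atoms: none
Why: Dehydrochlorination of the acid chloride gives a monoalkylketene that undergoes the known ketene/ynol ether [2+2] cycloaddition, the nucleophilic alkyne CH bonding to the ketene carbonyl carbon so that the methoxy group lands at C3 and the pyranonylmethyl group at C4 of the cyclobutenone; slow addition into excess alkyne suppresses ketene dimerisation, and the new C4 stereocentre is racemic and is destroyed in step 9.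

Step 9
Reactants: 15 (±)-3-[(2-methoxy-4-oxocyclobut-2-en-1-yl)methyl]-6-ethyl-4-methoxy-5-methylpyran-2-one; 12 methoxyacetylene
Product: 20 3-[(2-hydroxy-4,6-dimethoxyphenyl)methyl]-6-ethyl-4-methoxy-5-methylpyran-2-one, via vinylketene 16 (not isolated), via vinylcyclobutenone 17 (not isolated), via dienylketene 18 (not isolated), via cyclohexadienone 19 (not isolated)
Conditions: 12 (8 equiv), toluene, sealed tube, 120–140 °C
Reagents that add atoms: none
Why: Proposed new method: heat opens cyclobutenone 15 by 4π electrocyclic cleavage of its C1–C4 bond to vinylketene 16, whose ketene carbonyl carbon is attacked by the nucleophilic CH of methoxyacetylene, so that a regioselective [2+2] cycloaddition gives 17 (ketene carbon to alkyne CH, former cyclobutenone C2 to the methoxy-bearing alkyne carbon). A second 4π opening gives dienylketene 18, and ring B is closed by a thermal disrotatory 6π electrocyclisation between the ketene carbon and the diene terminus (the former cyclobutenone C4), after which dienone 19 tautomerises to phenol 20. The closest known reaction is the Danheiser benzannulation of 3-alkylcyclobutenones with alkoxyalkynes, whose second-stage intermediate is itself a 3-alkoxycyclobutenone that opens under the reaction conditions; new here is the 3-methoxy group on the starting cyclobutenone. Its vinylogous-ester stabilisation should raise the temperature of the first opening, which is why an ynol ether without β-hydrogens is used. No stereocentre is formed, and the racemic C4 centre of 15 becomes an aromatic carbon. The selectivity needed is regiochemical and comes from the ketene/ynol ether polarity, which places the new methoxy group meta to the hydroxyl and the bridge carbon between the hydroxyl and the older methoxy group; the fully substituted 4-methoxypyranone is a poor diene and a poor ketene trap and should not interfere.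

Step 10
Reactants: 20 3-[(2-hydroxy-4,6-dimethoxyphenyl)methyl]-6-ethyl-4-methoxy-5-methylpyran-2-one; 21 (R)-2-methylbutanoic acid
Product: 22 2-[(6-ethyl-4-methoxy-5-methyl-2-oxopyran-3-yl)methyl]-3,5-dimethoxyphenyl (2R)-2-methylbutanoate
Conditions: DCC, DMAP (cat.), CH2Cl2, 0 °C → rt
Reagents that add atoms: none
Why: Steglich esterification of the only free hydroxyl; no strong base and no acid chloride is involved, so the α-stereocentre of the acid should be carried over unchanged as (R).

Step 11
Reactants: 22 2-[(6-ethyl-4-methoxy-5-methyl-2-oxopyran-3-yl)methyl]-3,5-dimethoxyphenyl (2R)-2-methylbutanoate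
Product: 23 3-[[2-hydroxy-4,6-dimethoxy-3-[(2R)-2-methylbutanoyl]phenyl]methyl]-6-ethyl-4-methoxy-5-methylpyran-2-one
Conditions: TiCl4 (3 equiv), CH2Cl2, 0 °C → rt; then cold 1 M HCl
Reagents that add atoms: none
Why: Fries rearrangement: the titanium phenoxide should deliver the acyl group to the single free ortho carbon, where the product is held as a six-membered chelate, in preference to the para carbon flanked by two methoxy groups; low temperature and the absence of base protect the stereocentre.

Step 12
Reactants: 23 3-[[2-hydroxy-4,6-dimethoxy-3-[(2R)-2-methylbutanoyl]phenyl]methyl]-6-ethyl-4-methoxy-5-methylpyran-2-one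
Product: 24 3-[[2,4-dihydroxy-6-methoxy-3-[(2R)-2-methylbutanoyl]phenyl]methyl]-6-ethyl-4-hydroxy-5-methylpyran-2-one
Conditions: BCl3 (6 equiv), CH2Cl2, −78 °C → rt; then MeOH, aqueous NaHCO3
Reagents that add atoms: none
Why: Lewis-acid ether cleavage assisted by carbonyl coordination: BCl3 held at the aryl ketone should cleave the methoxy group ortho to it, and BCl3 at the lactone carbonyl turns the pyranone methoxy group into a methoxypyrylium-type methyl donor that chloride demethylates, while the methoxy group para to the ketone has no such assistance and is deactivated by conjugation; without base the stereocentre should stay (R).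

**Compound list**

1 | pentan-3-one | CCC(=O)CC | starting material
2 | (Z)-3-(trimethylsilyloxy)pent-2-ene (geometry immaterial) | C/C=C(/CC)O[Si](C)(C)C | intermediate
3 | malonyl dichloride | O=C(Cl)CC(=O)Cl | starting material
4 | 6-ethyl-4-hydroxy-5-methylpyran-2-one | CCc1oc(=O)cc(O)c1C | intermediate
5 | 6-ethyl-4-methoxy-5-methylpyran-2-one | CCc1oc(=O)cc(OC)c1C | intermediate
6 | 3-bromo-6-ethyl-4-methoxy-5-methylpyran-2-one | CCc1oc(=O)c(Br)c(OC)c1C | intermediate
7 | benzyl acrylate | C=CC(=O)OCc1ccccc1 | starting material
8 | benzyl (E)-3-(6-ethyl-4-methoxy-5-methyl-2-oxopyran-3-yl)prop-2-enoate | CCc1oc(=O)c(/C=C/C(=O)OCc2ccccc2)c(OC)c1C | intermediate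
9 | 3-(6-ethyl-4-methoxy-5-methyl-2-oxopyran-3-yl)propanoic acid | CCc1oc(=O)c(CCC(=O)O)c(OC)c1C | intermediate
10 | chloroacetaldehyde dimethyl acetal (2-chloro-1,1-dimethoxyethane) | COC(CCl)OC | starting material
11 | sodium methoxyacetylide | [Na+].[C-]#COC | intermediate
12 | methoxyacetylene | C#COC | intermediate
13 | 3-(6-ethyl-4-methoxy-5-methyl-2-oxopyran-3-yl)propanoyl chloride | CCc1oc(=O)c(CCC(=O)Cl)c(OC)c1C | intermediate
14 | 6-ethyl-4-methoxy-5-methyl-3-(3-oxoprop-2-en-1-yl)pyran-2-one (ketene) | CCc1oc(=O)c(CC=C=O)c(OC)c1C | intermediate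
15 | (±)-3-[(2-methoxy-4-oxocyclobut-2-en-1-yl)methyl]-6-ethyl-4-methoxy-5-methylpyran-2-one | COC1=CC(=O)C1Cc1c(OC)c(C)c(CC)oc1=O | intermediate
16 | 6-ethyl-4-methoxy-3-(3-methoxy-5-oxopenta-2,4-dien-1-yl)-5-methylpyran-2-one (vinylketene; alkene geometry not fixed) | O=C=CC(OC)=CCc1c(OC)c(C)c(CC)oc1=O | intermediate
17 | 6-ethyl-4-methoxy-3-[3-methoxy-3-(2-methoxy-4-oxocyclobut-2-en-1-yl)prop-2-en-1-yl]-5-methylpyran-2-one (racemic; alkene geometry not fixed) | O=C1C=C(OC)C1C(OC)=CCc1c(OC)c(C)c(CC)oc1=O | intermediate
18 | 3-(3,5-dimethoxy-7-oxohepta-2,4,6-trien-1-yl)-6-ethyl-4-methoxy-5-methylpyran-2-one (dienylketene; alkene geometry not fixed) | O=C=CC(OC)=CC(OC)=CCc1c(OC)c(C)c(CC)oc1=O | intermediate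
19 | (±)-3-[(2,4-dimethoxy-6-oxocyclohexa-2,4-dien-1-yl)methyl]-6-ethyl-4-methoxy-5-methylpyran-2-one | O=C1C=C(OC)C=C(OC)C1Cc1c(OC)c(C)c(CC)oc1=O | intermediate
20 | 3-[(2-hydroxy-4,6-dimethoxyphenyl)methyl]-6-ethyl-4-methoxy-5-methylpyran-2-one | COc1cc(O)c(Cc2c(OC)c(C)c(CC)oc2=O)c(OC)c1 | intermediate
21 | (R)-2-methylbutanoic acid | CC[C@@H](C)C(=O)O | starting material
22 | 2-[(6-ethyl-4-methoxy-5-methyl-2-oxopyran-3-yl)methyl]-3,5-dimethoxyphenyl (2R)-2-methylbutanoate | CC[C@@H](C)C(=O)Oc1cc(OC)cc(OC)c1Cc1c(OC)c(C)c(CC)oc1=O | intermediate
23 | 3-[[2-hydroxy-4,6-dimethoxy-3-[(2R)-2-methylbutanoyl]phenyl]methyl]-6-ethyl-4-methoxy-5-methylpyran-2-one | CC[C@@H](C)C(=O)c1c(O)c(Cc2c(OC)c(C)c(CC)oc2=O)c(OC)cc1OC | intermediate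
24 | 3-[[2,4-dihydroxy-6-methoxy-3-[(2R)-2-methylbutanoyl]phenyl]methyl]-6-ethyl-4-hydroxy-5-methylpyran-2-one | CCc1oc(=O)c(Cc2c(OC)cc(O)c(C(=O)[C@H](C)CC)c2O)c(O)c1C | target

**Step count**

Total steps: 12. Longest linear sequence: 11 steps (steps 1–6 and 8–12); step 7 is a one-step side branch.

**Steps most likely to fail**

1. Step 9 (proposed new method). The vinylogous-ester cyclobutenone may not open below the temperature at which the ynol ether oligomerises, or the vinylketene may be lost to dimerisation or to acylation of the product phenol before it meets the alkyne.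
Fallback (known chemistry), setting out from 4 and 21 and returning at 24: acid 21 is converted with oxalyl chloride into (2R)-2-methylbutanoyl chloride F1, which acylates phloroglucinol under Friedel–Crafts conditions (AlCl3, CH2Cl2/nitromethane) to (2R)-2-methyl-1-(2,4,6-trihydroxyphenyl)butan-1-one F2. One equivalent of dimethyl sulfate with K2CO3 should methylate the non-chelated para hydroxyl to give (2R)-1-(2,6-dihydroxy-4-methoxyphenyl)-2-methylbutan-1-one F3. Pyranone 4 with Eschenmoser's salt gives the Mannich base 3-[(dimethylamino)methyl]-6-ethyl-4-hydroxy-5-methylpyran-2-one F4. Warming F4 with F3 should expel dimethylamine and alkylate one of the two equivalent free ring carbons of F3, which gives 24 directly.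

2. Step 12. Cleavage of the aryl methyl ether beside the ketone may stall because the ketone oxygen is already tied up in the boron chelate of the neighbouring phenoxide; forcing the reaction then endangers the para methoxy group and, through enolisation, the stereocentre. The pyranone methyl ether may also lag.
Fallback, setting out from 23 and returning at 24: the chelated phenol is acetylated (Ac2O, pyridine, DMAP) to 2-[(6-ethyl-4-methoxy-5-methyl-2-oxopyran-3-yl)methyl]-3,5-dimethoxy-6-[(2R)-2-methylbutanoyl]phenyl acetate F7, in which the ketone is free to chelate BCl3 together with the adjacent methoxy group. BCl3 at low temperature should then give 2-[(6-ethyl-4-hydroxy-5-methyl-2-oxopyran-3-yl)methyl]-5-hydroxy-3-methoxy-6-[(2R)-2-methylbutanoyl]phenyl acetate F8, and brief methanolysis (K2CO3 cat., MeOH, 0 °C) removes the acetate to give 24.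

3. Step 11. The acyl group may migrate to the ring carbon para to the phenol (between the two methoxy carbons), scramble intermolecularly, or lose stereochemical integrity through enolisation of the acylium or ketone complex; the acid may also cleave the benzylic bridge.
Fallback, setting out from 20 and returning at 24: phenol 20 is O-methylated (MeI, K2CO3, acetone) to 6-ethyl-4-methoxy-5-methyl-3-[(2,4,6-trimethoxyphenyl)methyl]pyran-2-one F5, whose two free ring carbons are equivalent by symmetry. Friedel–Crafts acylation with acid 21 and trifluoroacetic anhydride (mixed anhydride, rt) can then give only 6-ethyl-4-methoxy-5-methyl-3-[[2,4,6-trimethoxy-3-[(2R)-2-methylbutanoyl]phenyl]methyl]pyran-2-one F6. BCl3 under the conditions of step 12 should remove the two methyl groups ortho to the ketone and the pyranone methyl group, giving 24.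

**Further compounds**

F1 | step 9 | (2R)-2-methylbutanoyl chloride | CC[C@@H](C)C(=O)Cl
F2 | step 9 | (2R)-2-methyl-1-(2,4,6-trihydroxyphenyl)butan-1-one | CC[C@@H](C)C(=O)c1c(O)cc(O)cc1O
F3 | step 9 | (2R)-1-(2,6-dihydroxy-4-methoxyphenyl)-2-methylbutan-1-one | CC[C@@H](C)C(=O)c1c(O)cc(OC)cc1O
F4 | step 9 | 3-[(dimethylamino)methyl]-6-ethyl-4-hydroxy-5-methylpyran-2-one | CCc1oc(=O)c(CN(C)C)c(O)c1C
F5 | step 11 | 6-ethyl-4-methoxy-5-methyl-3-[(2,4,6-trimethoxyphenyl)methyl]pyran-2-one | COc1cc(OC)c(Cc2c(OC)c(C)c(CC)oc2=O)c(OC)c1
F6 | step 11 | 6-ethyl-4-methoxy-5-methyl-3-[[2,4,6-trimethoxy-3-[(2R)-2-methylbutanoyl]phenyl]methyl]pyran-2-one | CC[C@@H](C)C(=O)c1c(OC)cc(OC)c(Cc2c(OC)c(C)c(CC)oc2=O)c1OC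
F7 | step 12 | 2-[(6-ethyl-4-methoxy-5-methyl-2-oxopyran-3-yl)methyl]-3,5-dimethoxy-6-[(2R)-2-methylbutanoyl]phenyl acetate | CC[C@@H](C)C(=O)c1c(OC(C)=O)c(Cc2c(OC)c(C)c(CC)oc2=O)c(OC)cc1OC
F8 | step 12 | 2-[(6-ethyl-4-hydroxy-5-methyl-2-oxopyran-3-yl)methyl]-5-hydroxy-3-methoxy-6-[(2R)-2-methylbutanoyl]phenyl acetate | CC[C@@H](C)C(=O)c1c(OC(C)=O)c(Cc2c(O)c(C)c(CC)oc2=O)c(OC)cc1O
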